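**Retrosynthetic overview**

1. Target 27 ⇐ allyl ester 24 (acetonide/TES removal, acetylation of O14 and O15, deallylation) ⇐ formyl ester 21 (C19 formyl → C19 methyl).
2. 21 ⇐ 20: ring A (C1–C5, C10) is closed last by a Claisen ring contraction of a 2-cyclohexenyl-3,4-dihydro-2H-pyran-5-carboxylate; the O–C1 bond is exchanged for the C4–C5 bond, which sets C4, C5 and the C1=C10 alkene in one operation.
3. Enabling feature: in ring A the C1=C10 double bond lies γ,δ to the one-carbon groups on quaternary C4 (C19–C4–C5–C10=C1), and C1 and C4 are already joined through C2–C3; ring A can therefore be written as an allyl vinyl ether (O–C19H=C4 / C1–C10=C5) held in a six-membered O-heterocycle.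
4. 20 ⇐ enal 12 (reagent-controlled allylboration sets C1; hydroformylation, dehydration and C-acylation/alcoholysis build the pyran) ⇐ ring-B ketone 9 via enol triflate 11.
5. Ring B is carbocyclic from the start (2-methylcyclohex-2-enone: asymmetric methyl addition sets C8, Mukaiyama–Michael addition to enone 3 sets C9, chelation-controlled MeMgBr sets C13, C14 comes from the glycerate pool). Ring order: ring B, temporary dihydropyran, ring A.

Key step: step 14

Remark: locants are halimane locants (ring A: C1–C5, C10; ring B: C5–C10; side chain C11–C15 with C16 on C13; C17 on C8; C18 = carboxyl carbon and C19 = the other carbon on C4; C20 on C9). Sc = (3R)-3-[(4S)-2,2-dimethyl-1,3-dioxolan-4-yl]-3-(triethylsilyloxy)butyl; Cy = (5R,6S)-5,6-dimethyl-6-Sc-cyclohex-1-en-1-yl. The copper ligand antipode in step 3 is the one that gives the 3R centre; (−)-B-allyldiisopinocampheylborane is the reagent derived from (+)-α-pinene and is assumed to be bought as a solution.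

**Route**

Step 1
Reactants: 1 methyl (4S)-2,2-dimethyl-1,3-dioxolane-4-carboxylate
Product: 2 (4S)-N-methoxy-N,2,2-trimethyl-1,3-dioxolane-4-carboxamide
Conditions: MeNH(OMe)·HCl, i-PrMgCl, THF, −20 °C
Reagents that add atoms: N,O-dimethylhydroxylamine hydrochloride, CNOC.Cl
Why: Weinreb amide formation by attack of the magnesium amide on the ester, at a temperature at which the α-alkoxy stereocentre should not enolise.

Step 2
Reactants: 2 (4S)-N-methoxy-N,2,2-trimethyl-1,3-dioxolane-4-carboxamide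
Product: 3 1-[(4S)-2,2-dimethyl-1,3-dioxolan-4-yl]prop-2-en-1-one
Conditions: CH2=CHMgBr, THF, −78 to 0 °C; inverse quench into cold aq. NaHSO4
Reagents that add atoms: vinylmagnesium bromide, C=C[Mg]Br
Why: Weinreb ketone synthesis, in which the chelated tetrahedral adduct prevents over-addition and the acidic inverse quench prevents amine addition to the enone; the stereocentre is not touched.

Step 3
Reactants: 4 2-methylcyclohex-2-en-1-one
Product: 6 trimethyl{[(3R)-2,3-dimethylcyclohex-1-en-1-yl]oxy}silane, via aluminium enolate 5 (not isolated)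
Conditions: Me3Al, CuTC (2 mol %), BINOL-based phosphoramidite (4 mol %), Et2O, −30 °C; then TMSOTf, THF, 0 °C
Reagents that add atoms: trimethylaluminium, C[Al](C)C; trimethylsilyl trifluoromethanesulfonate, C[Si](C)(C)OS(=O)(=O)C(F)(F)F
Why: copper-catalysed asymmetric conjugate addition in which the chiral ligand selects the enone face and sets C8 (R), followed by O-silylation of the enolate, which fixes the enol ether between C9 and C10.

Step 4
Reactants: 6 trimethyl{[(3R)-2,3-dimethylcyclohex-1-en-1-yl]oxy}silane; 3 1-[(4S)-2,2-dimethyl-1,3-dioxolan-4-yl]prop-2-en-1-one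
Product: 7 (2S,3R)-2-{3-[(4S)-2,2-dimethyl-1,3-dioxolan-4-yl]-3-oxopropyl}-2,3-dimethylcyclohexan-1-one
Conditions: BF3·OEt2, i-PrOH, CH2Cl2, −78 °C
Reagents that add atoms: none
Why: Mukaiyama–Michael addition of a tetrasubstituted silyl enol ether to a Lewis-acid-activated vinyl ketone, in which the acceptor should add anti to the pseudoaxial C8 methyl group and so set quaternary C9 (S) with C17 and C20 cis.

Step 5
Reactants: 7 (2S,3R)-2-{3-[(4S)-2,2-dimethyl-1,3-dioxolan-4-yl]-3-oxopropyl}-2,3-dimethylcyclohexan-1-one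
Product: 8 (2S,3R)-2-{(3R)-3-[(4S)-2,2-dimethyl-1,3-dioxolan-4-yl]-3-hydroxybutyl}-2,3-dimethylcyclohexan-1-one
Conditions: MeMgBr, CH2Cl2/Et2O, −78 °C
Reagents that add atoms: methylmagnesium bromide, C[Mg]Br
Why: Cram-chelate-controlled Grignard addition to an α-alkoxy ketone, in which magnesium bridges the C13 carbonyl and the dioxolane oxygen on C14 and methyl enters from the C14–H side to give 13R, while the hindered, non-chelating ring ketone should be left.

Step 6
Reactants: 8 (2S,3R)-2-{(3R)-3-[(4S)-2,2-dimethyl-1,3-dioxolan-4-yl]-3-hydroxybutyl}-2,3-dimethylcyclohexan-1-one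
Product: 9 (2S,3R)-2,3-dimethyl-2-Sc-cyclohexan-1-one
Conditions: TESOTf, 2,6-lutidine, CH2Cl2, −78 °C
Reagents that add atoms: triethylsilyl trifluoromethanesulfonate, CC[Si](CC)(CC)OS(=O)(=O)C(F)(F)F
Why: silylation of a tertiary alcohol with a silyl triflate, done cold with a weak base so that the ketone is not converted to its enol ether.

Step 7
Reactants: 9 (2S,3R)-2,3-dimethyl-2-Sc-cyclohexan-1-one
Product: 11 Cy trifluoromethanesulfonate, via potassium enolate 10 (not isolated)
Conditions: KHMDS, THF, −78 °C; then PhNTf2, −78 to 0 °C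
Reagents that add atoms: N-phenylbis(trifluoromethanesulfonimide), O=S(=O)(N(c1ccccc1)S(=O)(=O)C(F)(F)F)C(F)(F)F
Why: enolisation can only go toward C5 because C9 is quaternary, and O-sulfonylation of the enolate gives the C10=C5 enol triflate.

Step 8
Reactants: 11 Cy trifluoromethanesulfonate
Product: 12 Cy-carbaldehyde [(5R,6S)-5,6-dimethyl-6-Sc-cyclohex-1-ene-1-carbaldehyde]
Conditions: Pd(OAc)2 (5 mol %), dppp, CO (1 atm), Et3SiH, Et3N, DMF, 70 °C
Reagents that add atoms: carbon monoxide, [C-]#[O+]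
Why: palladium-catalysed reductive carbonylation of an alkenyl triflate (oxidative addition, CO insertion, hydride transfer from the silane) installs C1 as an enal.

Step 9
Reactants: 12 Cy-carbaldehyde
Product: 14 (1S)-1-Cy-but-3-en-1-ol, via borinate 13 (not isolated)
Conditions: (−)-Ipc2B(allyl), Et2O, −78 °C; then NaOH, H2O2
Reagents that add atoms: (−)-B-allyldiisopinocampheylborane, C=CCB([C@@H]1C[C@@H]2C[C@H]([C@H]1C)C2(C)C)[C@@H]1C[C@@H]2C[C@H]([C@H]1C)C2(C)C
Why: asymmetric allylboration through a closed chair (Zimmerman–Traxler) transition state, in which the (+)-α-pinene-derived reagent should deliver allyl to the aldehyde face that gives 1S under reagent control.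

Step 10
Reactants: 14 (1S)-1-Cy-but-3-en-1-ol
Product: 16 (6S)-6-Cy-tetrahydro-2H-pyran-2-ol (anomer mixture), via hydroxy aldehyde 15 (not isolated)
Conditions: Rh(acac)(CO)2 (1 mol %), Xantphos, CO/H2 (1:1, 10 bar), toluene, 70 °C
Reagents that add atoms: carbon monoxide, [C-]#[O+]
Why: linear-selective rhodium hydroformylation of the terminal alkene gives the δ-hydroxy aldehyde, which closes to the lactol, while the trisubstituted ring alkene should be inert and C1 is not touched.

Step 11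
Reactants: 16 (6S)-6-Cy-tetrahydro-2H-pyran-2-ol
Product: 18 (2S)-2-Cy-3,4-dihydro-2H-pyran, via anomeric mesylate 17 (not isolated)
Conditions: MsCl, Et3N, CH2Cl2, 0 to 40 °C
Reagents that add atoms: none
Why: elimination of an anomeric sulfonate (glycal-type dehydration of a 2-deoxy lactol) gives the cyclic enol ether without breaking the C1–O bond.

Step 12
Reactants: 18 (2S)-2-Cy-3,4-dihydro-2H-pyran
Product: 19 2,2,2-trichloro-1-[(2S)-2-Cy-3,4-dihydro-2H-pyran-5-yl]ethan-1-one
Conditions: Cl3CCOCl, pyridine, CH2Cl2, 0 to 23 °C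
Reagents that add atoms: trichloroacetyl chloride, O=C(Cl)C(Cl)(Cl)Cl
Why: electrophilic C-acylation of an enol ether at its β-carbon puts the future C18 on C4, and the ring-B alkene, which is not an enol ether, should not react.

Step 13
Reactants: 19 2,2,2-trichloro-1-[(2S)-2-Cy-3,4-dihydro-2H-pyran-5-yl]ethan-1-one
Product: 20 allyl (2S)-2-Cy-3,4-dihydro-2H-pyran-5-carboxylate
Conditions: allyl alcohol, K2CO3 (cat.), 23 °C
Reagents that add atoms: allyl alcohol, C=CCO
Why: haloform-type cleavage of the trichloromethyl ketone by alkoxide gives the vinylogous carbonate ester under mild base.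

Step 14
Reactants: 20 allyl (2S)-2-Cy-3,4-dihydro-2H-pyran-5-carboxylate
Product: 21 allyl (4S,5S,8R,9S,13R,14S)-14,15-isopropylidenedioxy-19-oxo-13-(triethylsilyloxy)halim-1(10)-en-18-oate
Conditions: o-dichlorobenzene, BSA (5 mol %), BHT, sealed tube, 190 °C
Reagents that add atoms: none
Why: Concerted suprafacial [3,3]-sigmatropic (Claisen) shift of the allyl vinyl ether O–C19H=C4 / C1–C10=C5, in which the O–C1 bond breaks as C4–C5 forms, C19 becomes the formyl group and the double bond moves to C1=C10. The closest known reactions are the thermal Claisen ring contraction of 2-alkenyl-3,4-dihydro-2H-pyrans to cyclohex-3-enecarbaldehydes and the lactone-enolate Claisen ring contraction. Ring A closes by C4–C5 bond formation with all three allyl carbons (C1, C10, C5) inside the new ring, and the C2–C3 tether between C1 and C4 allows only a boat-like, bicyclo[2.2.2]-type transition state. C5 (S) is set by 1,3-chirality transfer from C1 (S), because the new bond must form on the allyl face from which the oxygen leaves; C4 (S) is set by the ring-locked enol ether geometry in that boat, which places the ester cis to H5 and the formyl group (the future C19 methyl) cis to C6; the alkene position follows from the mechanism. The step needs the [3,3] shift to outrun retro-hetero-Diels–Alder cleavage and ionisation of the allylic C1–O bond, and it needs the pyran to reach the ring-B face that carries C20; neutral, non-polar, acid-free conditions, the tether and the small C19–H that sits over C10/C9 (with ring B placing C20 pseudo-equatorial) should secure this.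

Step 15
Reactants: 21 allyl (4S,5S,8R,9S,13R,14S)-14,15-isopropylidenedioxy-19-oxo-13-(triethylsilyloxy)halim-1(10)-en-18-oate
Product: 22 19-(E)-tosylhydrazone of 21
Conditions: TsNHNH2, THF/MeOH, 40 °C
Reagents that add atoms: 4-methylbenzenesulfonohydrazide, Cc1ccc(cc1)S(=O)(=O)NN
Why: condensation of the aldehyde with the sulfonyl hydrazide under neutral conditions, which should not cleave the non-enolisable α-formyl ester.

Step 16
Reactants: 22 19-(E)-tosylhydrazone of 21
Product: 24 allyl (4S,5S,8R,9S,13R,14S)-14,15-isopropylidenedioxy-13-(triethylsilyloxy)halim-1(10)-en-18-oate, via N-boryl hydrazide 23 (not isolated)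
Conditions: catecholborane, CHCl3, 0 °C; then NaOAc·3H2O, reflux
Reagents that add atoms: none
Why: tosylhydrazone reduction with catecholborane (hydride addition to C=N, then acetate-induced loss of sulfinate and of N2 from the diazene) turns the formyl group into the C19 methyl group without touching ester, alkene or the quaternary C4.

Step 17
Reactants: 24 allyl (4S,5S,8R,9S,13R,14S)-14,15-isopropylidenedioxy-13-(triethylsilyloxy)halim-1(10)-en-18-oate
Product: 25 allyl (4S,5S,8R,9S,13R,14S)-13,14,15-trihydroxyhalim-1(10)-en-18-oate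
Conditions: 1 M aq. HCl, THF, 23 °C
Reagents that add atoms: none
Why: dilute acid hydrolysis of the acetonide and the tertiary silyl ether, mild enough that the C1=C10 alkene should not be protonated.

Step 18
Reactants: 25 allyl (4S,5S,8R,9S,13R,14S)-13,14,15-trihydroxyhalim-1(10)-en-18-oate
Product: 26 allyl (4S,5S,8R,9S,13R,14S)-14,15-diacetoxy-13-hydroxyhalim-1(10)-en-18-oate
Conditions: Ac2O, pyridine, 0 to 23 °C
Reagents that add atoms: acetic anhydride, CC(=O)OC(C)=O
Why: acylation of the primary and the secondary hydroxyl group, the tertiary C13 hydroxyl group being too hindered to react without an acyl-transfer catalyst.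

Step 19
Reactants: 26 allyl (4S,5S,8R,9S,13R,14S)-14,15-diacetoxy-13-hydroxyhalim-1(10)-en-18-oate
Product: 27 (4S,5S,8R,9S,13R,14S)-14,15-diacetoxy-13-hydroxyhalim-1(10)-en-18-oic acid
Conditions: Pd(PPh3)4 (5 mol %), morpholine, THF, 23 °C
Reagents that add atoms: none
Why: palladium(0)-catalysed allyl transfer (Tsuji–Trost deallylation) to morpholine frees the hindered acid under neutral conditions that leave both acetates in place.

**Compound list**

1 | methyl (4S)-2,2-dimethyl-1,3-dioxolane-4-carboxylate | CC1(C)OC[C@H](O1)C(=O)OC | starting material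
2 | (4S)-N-methoxy-N,2,2-trimethyl-1,3-dioxolane-4-carboxamide | CC1(C)OC[C@H](O1)C(=O)N(C)OC | intermediate
3 | 1-[(4S)-2,2-dimethyl-1,3-dioxolan-4-yl]prop-2-en-1-one | CC1(C)OC[C@H](O1)C(=O)C=C | intermediate
4 | 2-methylcyclohex-2-en-1-one | CC1=CCCCC1=O | starting material
5 | dimethylaluminium (3R)-2,3-dimethylcyclohex-1-en-1-olate | CC1=C(O[Al](C)C)CCC[C@H]1C | intermediate (not isolated)
6 | trimethyl{[(3R)-2,3-dimethylcyclohex-1-en-1-yl]oxy}silane | CC1=C(O[Si](C)(C)C)CCC[C@H]1C | intermediate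
7 | (2S,3R)-2-{3-[(4S)-2,2-dimethyl-1,3-dioxolan-4-yl]-3-oxopropyl}-2,3-dimethylcyclohexan-1-one | CC1(C)OC[C@H](O1)C(=O)CC[C@]2(C)C(=O)CCC[C@H]2C | intermediate
8 | (2S,3R)-2-{(3R)-3-[(4S)-2,2-dimethyl-1,3-dioxolan-4-yl]-3-hydroxybutyl}-2,3-dimethylcyclohexan-1-one | CC1(C)OC[C@H](O1)[C@](C)(O)CC[C@]2(C)C(=O)CCC[C@H]2C | intermediate
9 | (2S,3R)-2,3-dimethyl-2-Sc-cyclohexan-1-one | CC1(C)OC[C@H](O1)[C@](C)(O[Si](CC)(CC)CC)CC[C@]2(C)C(=O)CCC[C@H]2C | intermediate
10 | potassium (5R,6S)-5,6-dimethyl-6-Sc-cyclohex-1-en-1-olate | CC1(C)OC[C@H](O1)[C@](C)(O[Si](CC)(CC)CC)CC[C@]2(C)C([O-])=CCC[C@H]2C.[K+] | intermediate (not isolated)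
11 | Cy trifluoromethanesulfonate | CC1(C)OC[C@H](O1)[C@](C)(O[Si](CC)(CC)CC)CC[C@]2(C)C(OS(=O)(=O)C(F)(F)F)=CCC[C@H]2C | intermediate
12 | Cy-carbaldehyde, (5R,6S)-5,6-dimethyl-6-Sc-cyclohex-1-ene-1-carbaldehyde | CC1(C)OC[C@H](O1)[C@](C)(O[Si](CC)(CC)CC)CC[C@]2(C)C(C=O)=CCC[C@H]2C | intermediate
13 | (1S)-1-Cy-but-3-en-1-yl diisopinocampheylborinate | CC1(C)OC[C@H](O1)[C@](C)(O[Si](CC)(CC)CC)CC[C@]2(C)C([C@@H](OB([C@@H]3C[C@@H]4C[C@H]([C@H]3C)C4(C)C)[C@@H]3C[C@@H]4C[C@H]([C@H]3C)C4(C)C)CC=C)=CCC[C@H]2C | intermediate (not isolated)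
14 | (1S)-1-Cy-but-3-en-1-ol | CC1(C)OC[C@H](O1)[C@](C)(O[Si](CC)(CC)CC)CC[C@]2(C)C([C@@H](O)CC=C)=CCC[C@H]2C | intermediate
15 | (5S)-5-Cy-5-hydroxypentanal | CC1(C)OC[C@H](O1)[C@](C)(O[Si](CC)(CC)CC)CC[C@]2(C)C([C@@H](O)CCCC=O)=CCC[C@H]2C | intermediate (not isolated)
16 | (6S)-6-Cy-tetrahydro-2H-pyran-2-ol, anomer mixture | CC1(C)OC[C@H](O1)[C@](C)(O[Si](CC)(CC)CC)CC[C@]2(C)C([C@@H]3CCCC(O)O3)=CCC[C@H]2C | intermediate
17 | (6S)-6-Cy-tetrahydro-2H-pyran-2-yl methanesulfonate | CC1(C)OC[C@H](O1)[C@](C)(O[Si](CC)(CC)CC)CC[C@]2(C)C([C@@H]3CCCC(OS(C)(=O)=O)O3)=CCC[C@H]2C | intermediate (not isolated)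
18 | (2S)-2-Cy-3,4-dihydro-2H-pyran | CC1(C)OC[C@H](O1)[C@](C)(O[Si](CC)(CC)CC)CC[C@]2(C)C([C@@H]3CCC=CO3)=CCC[C@H]2C | intermediate
19 | 2,2,2-trichloro-1-[(2S)-2-Cy-3,4-dihydro-2H-pyran-5-yl]ethan-1-one | CC1(C)OC[C@H](O1)[C@](C)(O[Si](CC)(CC)CC)CC[C@]2(C)C([C@@H]3CCC(C(=O)C(Cl)(Cl)Cl)=CO3)=CCC[C@H]2C | intermediate
20 | allyl (2S)-2-Cy-3,4-dihydro-2H-pyran-5-carboxylate | CC1(C)OC[C@H](O1)[C@](C)(O[Si](CC)(CC)CC)CC[C@]2(C)C([C@@H]3CCC(C(=O)OCC=C)=CO3)=CCC[C@H]2C | intermediate
21 | allyl (4S,5S,8R,9S,13R,14S)-14,15-isopropylidenedioxy-19-oxo-13-(triethylsilyloxy)halim-1(10)-en-18-oate | CC1(C)OC[C@H](O1)[C@](C)(O[Si](CC)(CC)CC)CC[C@]2(C)C3=CCC[C@](C=O)(C(=O)OCC=C)[C@H]3CC[C@H]2C | intermediate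
22 | 19-(E)-tosylhydrazone of 21 | CC1(C)OC[C@H](O1)[C@](C)(O[Si](CC)(CC)CC)CC[C@]2(C)C3=CCC[C@](/C=N/NS(=O)(=O)c4ccc(C)cc4)(C(=O)OCC=C)[C@H]3CC[C@H]2C | intermediate
23 | N-(1,3,2-benzodioxaborol-2-yl) hydrazide from hydride addition to C19 of 22 | CC1(C)OC[C@H](O1)[C@](C)(O[Si](CC)(CC)CC)CC[C@]2(C)C3=CCC[C@](CN(B4Oc5ccccc5O4)NS(=O)(=O)c4ccc(C)cc4)(C(=O)OCC=C)[C@H]3CC[C@H]2C | intermediate (not isolated)
24 | allyl (4S,5S,8R,9S,13R,14S)-14,15-isopropylidenedioxy-13-(triethylsilyloxy)halim-1(10)-en-18-oate | CC1(C)OC[C@H](O1)[C@](C)(O[Si](CC)(CC)CC)CC[C@]2(C)C3=CCC[C@](C)(C(=O)OCC=C)[C@H]3CC[C@H]2C | intermediate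
25 | allyl (4S,5S,8R,9S,13R,14S)-13,14,15-trihydroxyhalim-1(10)-en-18-oate | OC[C@H](O)[C@](C)(O)CC[C@]1(C)C2=CCC[C@](C)(C(=O)OCC=C)[C@H]2CC[C@H]1C | intermediate
26 | allyl (4S,5S,8R,9S,13R,14S)-14,15-diacetoxy-13-hydroxyhalim-1(10)-en-18-oate | CC(=O)OC[C@H](OC(C)=O)[C@](C)(O)CC[C@]1(C)C2=CCC[C@](C)(C(=O)OCC=C)[C@H]2CC[C@H]1C | intermediate
27 | (4S,5S,8R,9S,13R,14S)-14,15-diacetoxy-13-hydroxyhalim-1(10)-en-18-oic acid (CNP0224606.1) | CC(=O)OC[C@H](OC(C)=O)[C@](C)(O)CC[C@]1(C)C2=CCC[C@](C)(C(=O)O)[C@H]2CC[C@H]1C | target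

**Step count and risks**

Total step count: 19. Longest linear sequence: 18 steps (steps 1, 2 and 4–19).

Steps most likely to fail:

1. Step 14. The sigmatropic shift may be slow, because the enol ether is electron-poor and the boat transition state is crowded next to quaternary C9. Heterolysis of the allylic C1–O bond or retro-[4+2] fragmentation could then compete and erode the chirality transfer. The fallback sets out from 20 and comes back at 24, and uses the electron-rich 5-alkyl enol ether, the substrate type for which this thermal ring contraction is best established. DIBAL-H (CH2Cl2, −78 °C) should reduce the ester to the hydroxymethyl dihydropyran F1. NaH/PMBCl should give the PMB ether F2. Heating (toluene, 170 °C) should give the formyl compound F3 through the same boat, with CH2OPMB cis to H5. TsNHNH2 should give the tosylhydrazone F4, and catecholborane/NaOAc the C19-methyl PMB ether F5. DDQ should free the neopentyl alcohol F6, TEMPO/NaOCl/NaClO2 should oxidise it to the acid F7, and allyl bromide/K2CO3 (DMF) returns to 24.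

2. Step 16. Hydride transfer to the neopentyl C=N may be incomplete, and the α-formyl ester unit may lose its formyl carbon by retro-Claisen-type cleavage. The fallback sets out from 21 and comes back at 24. NaBH4 (MeOH, −20 °C) should give the hydroxymethyl ester F8, PhOC(S)Cl/pyridine/DMAP the thionocarbonate F9, and Bu3SnH/AIBN (toluene, 110 °C, Barton–McCombie deoxygenation) should give 24.

3. Step 8. At the hindered alkenyl position, hydride transfer to the alkenylpalladium species may outrun CO insertion, which would give hydrodetriflation. The fallback sets out from 9 and comes back at 12, bypassing the triflate. Condensation with 2,4,6-triisopropylbenzenesulfonohydrazide should give the trisylhydrazone F10; n-BuLi (2.2 equiv, THF/TMEDA, −78 to 0 °C) should give the alkenyllithium (Shapiro reaction), and a DMF quench should give 12.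

Further compounds

F1 | step 14 | [(2S)-2-Cy-3,4-dihydro-2H-pyran-5-yl]methanol | CC1(C)OC[C@H](O1)[C@](C)(O[Si](CC)(CC)CC)CC[C@]2(C)C([C@@H]3CCC(CO)=CO3)=CCC[C@H]2C
F2 | step 14 | (2S)-2-Cy-5-[(4-methoxybenzyloxy)methyl]-3,4-dihydro-2H-pyran | CC1(C)OC[C@H](O1)[C@](C)(O[Si](CC)(CC)CC)CC[C@]2(C)C([C@@H]3CCC(COCc4ccc(OC)cc4)=CO3)=CCC[C@H]2C
F3 | step 14 | 18-(4-methoxybenzyloxy)-14,15-isopropylidenedioxy-13-(triethylsilyloxy)halim-1(10)-en-19-al, configured at C4 and C5 as in 21 | CC1(C)OC[C@H](O1)[C@](C)(O[Si](CC)(CC)CC)CC[C@]2(C)C3=CCC[C@](C=O)(COCc4ccc(OC)cc4)[C@H]3CC[C@H]2C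
F4 | step 14 | 19-(E)-tosylhydrazone of F3 | CC1(C)OC[C@H](O1)[C@](C)(O[Si](CC)(CC)CC)CC[C@]2(C)C3=CCC[C@](/C=N/NS(=O)(=O)c4ccc(C)cc4)(COCc4ccc(OC)cc4)[C@H]3CC[C@H]2C
F5 | step 14 | (4S,5S,8R,9S,13R,14S)-18-(4-methoxybenzyloxy)-14,15-isopropylidenedioxy-13-(triethylsilyloxy)halim-1(10)-ene | CC1(C)OC[C@H](O1)[C@](C)(O[Si](CC)(CC)CC)CC[C@]2(C)C3=CCC[C@](C)(COCc4ccc(OC)cc4)[C@H]3CC[C@H]2C
F6 | step 14 | (4S,5S,8R,9S,13R,14S)-14,15-isopropylidenedioxy-13-(triethylsilyloxy)halim-1(10)-en-18-ol | CC1(C)OC[C@H](O1)[C@](C)(O[Si](CC)(CC)CC)CC[C@]2(C)C3=CCC[C@](C)(CO)[C@H]3CC[C@H]2C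
F7 | step 14 | (4S,5S,8R,9S,13R,14S)-14,15-isopropylidenedioxy-13-(triethylsilyloxy)halim-1(10)-en-18-oic acid | CC1(C)OC[C@H](O1)[C@](C)(O[Si](CC)(CC)CC)CC[C@]2(C)C3=CCC[C@](C)(C(=O)O)[C@H]3CC[C@H]2C
F8 | step 16 | allyl (4S,5S,8R,9S,13R,14S)-19-hydroxy-14,15-isopropylidenedioxy-13-(triethylsilyloxy)halim-1(10)-en-18-oate | CC1(C)OC[C@H](O1)[C@](C)(O[Si](CC)(CC)CC)CC[C@]2(C)C3=CCC[C@](CO)(C(=O)OCC=C)[C@H]3CC[C@H]2C
F9 | step 16 | 19-O-(phenoxythiocarbonyl) derivative of F8 | CC1(C)OC[C@H](O1)[C@](C)(O[Si](CC)(CC)CC)CC[C@]2(C)C3=CCC[C@](COC(=S)Oc4ccccc4)(C(=O)OCC=C)[C@H]3CC[C@H]2C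
F10 | step 8 | (E)-2,4,6-triisopropylbenzenesulfonylhydrazone of ketone 9 | CC1(C)OC[C@H](O1)[C@](C)(O[Si](CC)(CC)CC)CC[C@]2(C)/C(=N/NS(=O)(=O)c3c(C(C)C)cc(C(C)C)cc3C(C)C)CCC[C@H]2C
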